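## Analysis of the target

The target 38 is a C40 cyclopropylcarbinol of the prephytoene type, built on one cyclopropane (ring A) whose three carbons are all stereogenic and carry every substituent. Ca bears H and the (1E,5E,9E)-2,6,10,14-tetramethylpentadeca-1,5,9,13-tetraenyl group, Cb bears H and CH2OH, and Cc is quaternary with a methyl group and the (3E,7E)-4,8,12-trimethyltrideca-3,7,11-trienyl chain; the configuration is (1R,2R,3R) with Cb = C1, Cc = C2 and Ca = C3. The two long chains are cis to each other, and the CH2OH group is trans to both and therefore cis to the Cc methyl. There are seven C=C bonds, five of them stereogenic and E-configured, and one of these sits directly on Ca. The alcohol is a vinyl-substituted cyclopropylcarbinol, so acid or a leaving group on its oxygen invites cyclopropylcarbinyl cation rearrangement, and the polyene rules out late electrophilic oxidants, strong acid and hydrogenation. The hard points are the all-carbon quaternary centre inside a fully substituted three-membered ring, absolute stereocontrol, and forming the ring without touching seven other alkenes. The strategy rests on the fact that C1 of the Ca chain and C1–C2 of the Cc chain lie on the same face of ring A, so that together with Ca and Cc they can be tied into a five-membered ring (ring B) in which C1 of the Ca chain is a ketone carbon. Ca, Cc with its methyl, and these three carbons are then the skeleton of 3-methylcyclopent-2-en-1-one 7, and only Cb with its oxidised carbon has to be added.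

## Retrosynthetic reasoning

**38 from 37.** The last bond cut is the O–Si bond of the silyl ether 37. The oxygen stays silylated to the end because a free or activated vinylcyclopropylcarbinol would not survive organometallic or acidic steps. Fluoride cleavage is the only operation on the complete skeleton.

**37 from 35 and 31.** The C3–C4 bond of the tetraenyl chain is cut, an sp2–sp3 bond. The forward step is a Negishi coupling of alkenyl iodide 35 with zinc reagent 36 made from homofarnesyl iodide 31. The cut is placed here because C1 of this chain must stay on Ca (it is the former ketone carbon), and because a 2-iodoprop-1-enyl group can be made with defined geometry. The coupling must keep that geometry.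

**35 from 33.** The C–I bond is traced to the methyl alkyne 33 through alkenylzirconium 34. Syn hydrometalation puts the metal on the methyl-bearing carbon, trans to ring A. This fixes the E geometry of the Ca alkene without any olefination of uncertain selectivity.

**33 from 21 and 28.** The C2–C3 bond of the trienyl chain is cut, again sp3–sp2. The forward step couples zinc reagent 32, made from iodide 21, with the C14 alkenyl iodide 28. The two ring-B methylene carbons thus become C1 and C2 of the Cc chain, and the E alkene arrives preformed.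

**21 from 15 through 20, 18 and 16.** The iodoethyl arm and the propynyl group are traced to lactone 15. Reduction to lactol 16 and one-carbon homologation of its open form 17 turn the Ca carbonyl carbon into the ring-bound alkyne carbon of 18 and free the Cc arm as an alcohol. C-Methylation through 19 gives 20, and iodination gives 21. The lactone is what tells the two ends of the cleaved ring apart.

**15 from 12.** The lactone C–O bond and, before it, the C2–C3 bond of ring B are cut. Ozonolysis of silyl enol ether 12 gives silyl ester 13 and, after reduction, hydroxy acid 14. Its acid on Ca and hydroxyethyl arm on Cc are cis, so they close to 15. Cleavage can only occur on the C3 side, because the ketone cannot enolise toward the cyclopropane bridgehead.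

**12 from 9 through 10 and 11.** The Cb ester of 9 is brought to the alcohol oxidation level and protected. Doing this on enol ether 10 uses the enol ether as ketone protection, so the ester reduction to 11 and silylation to 12 need no redox detour.

**9 from 6 and 7 (key disconnection).** Both bonds from Cb to its ring neighbours are cut. Ylide 6 supplies Cb with its ester; enone 7 supplies Ca, Cc, the methyl and the roots of both chains. The forward reaction, through betaine 8, must add to the β-carbon, close the three-membered ring, place the ester exo and choose one enone face. Both partners are small and contain no other alkene.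

**6 from 1 and 4 through 2, 3 and 5.** The S–C bond of sulfonium salt 5 is cut to thiolane 3 and ethyl bromoacetate 4. The two C–S bonds of 3 are cut to dimesylate 2 of diol 1. Double inversion gives the C2-symmetric sulfide, so S-alkylation creates no sulfur stereocentre.

**28 and 31 from 22 and 23.** Both side-chain pieces come from one enyne 26, made by alkylating lithiated 23 (24) with geranyl bromide 22 and desilylating 25. Carbometalation of 26 gives alkenylalane 27, which is iodinated to 28. Part of 28 serves as the coupling partner of the Cc arm. The rest is converted by halogen–metal exchange into alkenyllithium 29, extended by two carbons to homofarnesol 30 and turned into 31. Every E alkene of the side chains is thus either bought with 22 or made once by syn carbometalation and carried on with retention.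

## Alternatives that were turned down

**Alternative 1: two-directional decarboxylative alkenylation.**
- Disconnection: both outer CH2–CH= bonds at once, C4–C5 of the tetraenyl chain and C2–C3 of the trienyl chain. Both outer C14 units are then the same alkenyl iodide (compound 28 of the present route), and the core is a cyclopropane diacid as its bis(N-hydroxyphthalimide) ester A2.
- Forward key step: cathodic reduction of A2 with NiCl2·glyme and 2,2'-bipyridine (sacrificial Mg anode) and two equivalents of 28. Two primary radicals form with loss of CO2 and each is captured by nickel, giving the silyl ether A1 of the target.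
- For: the end game is more convergent than the chosen one, since both chains arrive in one operation from one building block. It needs no organozinc reagents and tolerates polyenes.
- Against: A2 already contains ring A with all three stereocentres and the E alkene on Ca, so the step leaves the hard problem unsolved. A cyclopropanation and a stereodefined olefination would still be needed before it. Two couplings must succeed on one molecule, and singly coupled or reduced material would be hard to separate from A1.
- Comparison: it is stronger on late-stage convergence. The chosen route instead offers an actual construction of ring A and its stereocentres from 7, and still attaches the chains by two convergent couplings.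

**Alternative 2: carbene at the quaternary carbon, lactone carbonyl as latent methyl.**
- Disconnection: the Cc–Ca and Cc–Cb bonds. The precursor is the dienyl α-alkyl-α-diazoester A4, with both chains already in place.
- Forward key step: a chiral dirhodium carboxamidate such as Rh2(MEPY)4 (the enantiomer that delivers the drawn configuration) decomposes A4 and the carbene adds to the nearest E alkene. This closes ring A and a fused γ-lactone to give A3.
- For: one step makes ring A and all three stereocentres. The relative configuration is locked by the alkene geometry and the tether, and catalyst-controlled intramolecular cyclopropanation of allylic diazoacetates is well developed. On paper it is the shortest route.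
- Against: a carbene bearing an alkyl group with β-hydrogens tends to undergo 1,2-hydride shift to the enoate faster than it cyclopropanates. Carboxamidate catalysts are sluggish with disubstituted diazo esters. A4 offers eight alkenes and many allylic C–H bonds. After the key step the lactone carbonyl on Cc must become CH3; this means reduction to two cyclopropylcarbinyl alcohols, telling them apart, and deoxygenating one through intermediates that open vinylcyclopropanes.
- Comparison: it is stronger in step count if everything works. The chosen route has the Cc methyl present from the start (the methyl of 7) and never places a cation, radical or leaving group next to ring A.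

**Alternative 3: chrysanthemic acid pool and C–H insertion.**
- Disconnection: the bond between C1 and C2 of the Cc chain, that is, between one methyl carbon of a gem-dimethylcyclopropane and a carbene carbon. The same ring B is closed from the other side. The starting material is (1R,3R)-trans-chrysanthemic acid A7, converted in about four steps to diazoketone A6.
- Forward key step: Rh2(OAc)4 forms the carbene from A6, which inserts into a C–H bond of the cis methyl on Cc. This gives the bicyclic keto ester A5, the methyl ester analogue of 9.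
- For: Ca and Cb come enantiopure from the pool, so absolute configuration does not depend on a chiral reagent. On this point it is stronger than the chosen route. Only the cis methyl can reach the carbene, and A5 would enter the same downstream sequence.
- Against: insertion into a primary C–H bond is the least favourable class for rhodium carbenes, and an acceptor-only diazoketone carbene tends to dimerise or rearrange instead. The route is no shorter up to the bicycle.
- Comparison: it is stronger on enantiopurity and equal in length. The chosen route offers a polar, two-bond ring closure of a well-behaved reaction class, whose only open question is the degree of enantiocontrol, and that can be repaired by resolution.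

Key step: step 5

Remark on the chemistry: ylide 6 is assumed to attack the enone face that leads to 9 as drawn. If the opposite sense is found, the same sequence is run from the enantiomer of 1.

## Route

Step 1
Reactants: 1 (2S,5S)-hexane-2,5-diol
Product: 2 (2S,5S)-hexane-2,5-diyl dimethanesulfonate
Conditions: MsCl, Et3N, CH2Cl2, 0 °C
Reagents that add atoms: methanesulfonyl chloride, CS(=O)(=O)Cl
Why: O-sulfonylation of both secondary alcohols does not touch the carbinol carbons, so the (S,S) configuration is carried into a bis-electrophile.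

Step 2
Reactants: 2 (2S,5S)-hexane-2,5-diyl dimethanesulfonate
Product: 3 (2R,5R)-2,5-dimethylthiolane
Conditions: Na2S·9H2O, DMSO, 25 °C
Reagents that add atoms: sodium sulfide, [Na+].[Na+].[S-2]
Why: Two SN2 displacements by sulfide, the second a 5-exo-tet closure, invert both centres and should give only the C2-symmetric trans thiolane.

Step 3
Reactants: 3 (2R,5R)-2,5-dimethylthiolane; 4 ethyl bromoacetate
Product: 5 (2R,5R)-1-(2-ethoxy-2-oxoethyl)-2,5-dimethylthiolan-1-ium bromide
Conditions: acetone, 25 °C, 48 h
Reagents that add atoms: none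
Why: SN2 S-alkylation of a dialkyl sulfide by an α-bromo ester; because 3 is C2-symmetric its two sulfur lone pairs are equivalent and one sulfonium salt should form.

Step 4
Reactants: 5 (2R,5R)-1-(2-ethoxy-2-oxoethyl)-2,5-dimethylthiolan-1-ium bromide
Product: 6 ethyl 2-[(2R,5R)-2,5-dimethylthiolan-1-ium-1-yl]acetate ylide
Conditions: 50% aq NaOH, sat. aq K2CO3, CHCl3, 0–5 °C; organic phase dried (K2CO3), concentrated cold, used at once
Reagents that add atoms: none
Why: Deprotonation of the CH2 between sulfonium and ester gives an ester-stabilised ylide that is isolable like its dimethylsulfonium analogue; using it preformed keeps excess base out of the key step.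

Step 5
Reactants: 6 ethyl 2-[(2R,5R)-2,5-dimethylthiolan-1-ium-1-yl]acetate ylide; 7 3-methylcyclopent-2-en-1-one
Product: 9 ethyl (1R,5R,6R)-5-methyl-2-oxobicyclo[3.1.0]hexane-6-carboxylate (ester exo), via sulfonium enolate betaine 8 (not isolated)
Conditions: ClCH2CH2Cl (2 M), 40 °C
Reagents that add atoms: none
Why: This is a Michael-initiated ring closure (sulfonium ylide cyclopropanation): the ylide carbon of 6 adds to C3 of enone 7 to give betaine 8, and the enolate α-carbon then displaces the thiolane from the neighbouring carbon in a 3-exo-tet SN2 closure, forming the C5–C6 and C1–C6 bonds of 9. The closest known reaction is the cyclopropanation of cyclopent-2-en-1-one and other cyclic enones with the achiral ester ylide F1 and with chiral-sulfide versions of it; the β-methyl group slows the addition, hence the high concentration and mild heating. C5, the quaternary centre, is set by the enone face that the ylide carbon attacks, and this is controlled by the C2-symmetric thiolane, whose methyl groups shield the same side of the ylide in either rotamer. C1 needs no control, because a cyclopropane fused to a five-membered ring must be cis, which puts the carbonyl carbon and the ring CH2 on one face and the methyl on the other. C6 is set in the closure: the betaine carbon bearing ester and sulfonium is epimerisable, so both epimers should funnel through the less crowded transition state that places the ester exo, away from ring B. The step needs 1,4- over 1,2-addition (secured by ylide stabilisation), exo over endo closure (secured by the bicyclic geometry) and enone-face selectivity (secured only by the sulfide, the uncertain element). Sulfide 3 is released and can be recovered.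

Step 6
Reactants: 9 ethyl (1R,5R,6R)-5-methyl-2-oxobicyclo[3.1.0]hexane-6-carboxylate
Product: 10 ethyl (1R,5R,6R)-2-[(tert-butyldimethylsilyl)oxy]-5-methylbicyclo[3.1.0]hex-2-ene-6-carboxylate
Conditions: TBSOTf, Et3N, CH2Cl2, 0 °C
Reagents that add atoms: tert-butyldimethylsilyl trifluoromethanesulfonate, CC(C)(C)[Si](C)(C)OS(=O)(=O)C(F)(F)F
Why: Soft enolisation and O-silylation; only C3 can enolise, since a double bond to bridgehead C1 would be a cyclopropene-type alkene, so one silyl enol ether should form, which marks the bond to be cut and masks the ketone.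

Step 7
Reactants: 10 ethyl (1R,5R,6R)-2-[(tert-butyldimethylsilyl)oxy]-5-methylbicyclo[3.1.0]hex-2-ene-6-carboxylate
Product: 11 {(1R,5S,6R)-2-[(tert-butyldimethylsilyl)oxy]-5-methylbicyclo[3.1.0]hex-2-en-6-yl}methanol
Conditions: i-Bu2AlH (2.5 equiv), CH2Cl2, −78 → 0 °C; aq potassium sodium tartrate work-up
Reagents that add atoms: none
Why: Aluminium hydride reduction of the ester to the primary alcohol; silyl enol ethers are inert to hydride and to the neutral tartrate work-up, so no ketone protection or re-oxidation is needed (the C5 descriptor changes only by priority rules).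

Step 8
Reactants: 11 {(1R,5S,6R)-2-[(tert-butyldimethylsilyl)oxy]-5-methylbicyclo[3.1.0]hex-2-en-6-yl}methanol
Product: 12 tert-butyl({(1R,5S,6R)-2-[(tert-butyldimethylsilyl)oxy]-5-methylbicyclo[3.1.0]hex-2-en-6-yl}methoxy)diphenylsilane
Conditions: TBDPSCl, Et3N, DMAP (cat.), CH2Cl2, 0 → 25 °C
Reagents that add atoms: tert-butyl(chloro)diphenylsilane, CC(C)(C)[Si](Cl)(c1ccccc1)c1ccccc1
Why: Silylation of a primary alcohol under basic conditions that spare the enol ether; the TBDPS ether should survive ozone, hydrides, carbonate in methanol, butyllithium, organozinc and zirconium hydride reagents and is removed last by fluoride.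

Step 9
Reactants: 12 tert-butyl({(1R,5S,6R)-2-[(tert-butyldimethylsilyl)oxy]-5-methylbicyclo[3.1.0]hex-2-en-6-yl}methoxy)diphenylsilane
Product: 15 (1R,6S,7R)-7-{[(tert-butyldiphenylsilyl)oxy]methyl}-6-methyl-3-oxabicyclo[4.1.0]heptan-2-one, via oxo silyl ester 13 (not isolated), via hydroxy acid 14 (not isolated)
Conditions: O3, CH2Cl2/MeOH (4:1), −78 °C; NaBH4, −78 → 0 °C; then aq HCl to pH 3, CH2Cl2, 25 °C
Reagents that add atoms: ozone, [O-][O+]=O
Why: Ozonolysis (Criegee mechanism) of the electron-rich enol ether leaves the silyloxy carbon as a silyl ester on Ca and the other carbon as a peroxidic species that borohydride reduces to the alcohol; acid and hydroxyethyl arm are cis on ring A and should close to the δ-lactone (6-exo-trig) on acidification, with no stereocentre involved.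

Step 10
Reactants: 15 (1R,6S,7R)-7-{[(tert-butyldiphenylsilyl)oxy]methyl}-6-methyl-3-oxabicyclo[4.1.0]heptan-2-one
Product: 16 (1R,6S,7R)-7-{[(tert-butyldiphenylsilyl)oxy]methyl}-6-methyl-3-oxabicyclo[4.1.0]heptan-2-ol (both C2 epimers)
Conditions: i-Bu2AlH (1.1 equiv), CH2Cl2, −78 °C
Reagents that add atoms: none
Why: Partial reduction of a lactone to the lactol, which stops at the stable aluminium hemiacetal at low temperature; the new hemiacetal centre is of no consequence.

Step 11
Reactants: 16 (1R,6S,7R)-7-{[(tert-butyldiphenylsilyl)oxy]methyl}-6-methyl-3-oxabicyclo[4.1.0]heptan-2-ol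
Product: 18 2-[(1R,2R,3S)-2-{[(tert-butyldiphenylsilyl)oxy]methyl}-3-ethynyl-1-methylcyclopropyl]ethan-1-ol, via hydroxy aldehyde 17 (not isolated)
Conditions: dimethyl (1-diazo-2-oxopropyl)phosphonate, K2CO3, MeOH, 0 → 25 °C
Reagents that add atoms: dimethyl (1-diazo-2-oxopropyl)phosphonate, CC(=O)C(=[N+]=[N-])P(=O)(OC)OC
Why: Seyferth–Gilbert homologation in the Ohira–Bestmann form acts on the ring-opened tautomer 17 of the lactol, making the former ketone carbon the ring-bound alkyne carbon and freeing the Cc arm as a primary alcohol; the Ca hydrogen is a weakly acidic cyclopropyl C–H and the aldehyde already sits trans to the silyloxymethyl group, so epimerisation is not expected.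

Step 12
Reactants: 18 2-[(1R,2R,3S)-2-{[(tert-butyldiphenylsilyl)oxy]methyl}-3-ethynyl-1-methylcyclopropyl]ethan-1-ol
Product: 20 2-[(1R,2R,3R)-2-{[(tert-butyldiphenylsilyl)oxy]methyl}-1-methyl-3-(prop-1-yn-1-yl)cyclopropyl]ethan-1-ol, via dilithium alkoxide acetylide 19 (not isolated)
Conditions: n-BuLi (2.1 equiv), THF, −78 → −20 °C; MeI (1.1 equiv), −78 → 25 °C
Reagents that add atoms: iodomethane, CI
Why: Alkylation of a lithium acetylide; in the dianion the acetylide carbon is far more nucleophilic toward iodomethane in THF than the lithium alkoxide, so C-methylation should be selective.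

Step 13
Reactants: 20 2-[(1R,2R,3R)-2-{[(tert-butyldiphenylsilyl)oxy]methyl}-1-methyl-3-(prop-1-yn-1-yl)cyclopropyl]ethan-1-ol
Product: 21 tert-butyl{[(1R,2R,3R)-2-(2-iodoethyl)-2-methyl-3-(prop-1-yn-1-yl)cyclopropyl]methoxy}diphenylsilane
Conditions: I2, PPh3, imidazole, CH2Cl2, 0 → 25 °C
Reagents that add atoms: iodine, II
Why: Appel-type iodination of a primary alcohol through the alkoxyphosphonium salt; the carbinol carbon is two atoms from ring A, so no cyclopropylcarbinyl cation can form.

Step 14
Reactants: 22 (2E)-1-bromo-3,7-dimethylocta-2,6-diene (geranyl bromide); 23 trimethyl(prop-1-yn-1-yl)silane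
Product: 25 [(5E)-6,10-dimethylundeca-5,9-dien-1-yn-1-yl]trimethylsilane, via silylpropargyllithium 24 (not isolated)
Conditions: 23, n-BuLi, THF, −78 → −20 °C; then 22, −78 → 25 °C
Reagents that add atoms: none
Why: SN2 alkylation of a silyl-stabilised propargyl anion at the primary allylic bromide; the silyl group directs the ambident anion to react at the propargylic carbon and the E alkene of 22 is not involved.

Step 15
Reactants: 25 [(5E)-6,10-dimethylundeca-5,9-dien-1-yn-1-yl]trimethylsilane
Product: 26 (5E)-6,10-dimethylundeca-5,9-dien-1-yne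
Conditions: K2CO3 (cat.), MeOH, 25 °C
Reagents that add atoms: none
Why: Base-catalysed protodesilylation of an alkynylsilane by methoxide attack at silicon.

Step 16
Reactants: 26 (5E)-6,10-dimethylundeca-5,9-dien-1-yne
Product: 28 (1E,5E)-1-iodo-2,6,10-trimethylundeca-1,5,9-triene, via alkenylalane 27 (not isolated)
Conditions: Me3Al (2 equiv), Cp2ZrCl2 (0.25 equiv), CH2Cl2, 25 °C; then I2, THF, −30 → 0 °C
Reagents that add atoms: trimethylaluminium, C[Al](C)C; iodine, II
Why: Negishi zirconium-catalysed carboalumination adds methyl and aluminium syn across the terminal alkyne with aluminium on the terminal carbon, and iodinolysis proceeds with retention, so the E iodide should result; the isolated trisubstituted alkenes are inert.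

Step 17
Reactants: 28 (1E,5E)-1-iodo-2,6,10-trimethylundeca-1,5,9-triene
Product: 30 (3E,7E)-4,8,12-trimethyltrideca-3,7,11-trien-1-ol (homofarnesol), via alkenyllithium 29 (not isolated)
Conditions: t-BuLi (2.1 equiv), Et2O, −78 °C; then oxirane (excess), −78 → 0 °C
Reagents that add atoms: oxirane, C1CO1
Why: Iodine–lithium exchange on an alkenyl iodide with two equivalents of tert-butyllithium is fast at −78 °C and keeps the alkene geometry, and the configurationally stable alkenyllithium opens oxirane by SN2 attack, so the homoallylic alcohol should form with the 3E alkene intact.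

Step 18
Reactants: 30 (3E,7E)-4,8,12-trimethyltrideca-3,7,11-trien-1-ol
Product: 31 (3E,7E)-1-iodo-4,8,12-trimethyltrideca-3,7,11-triene
Conditions: I2, PPh3, imidazole, CH2Cl2, 0 → 25 °C
Reagents that add atoms: iodine, II
Why: Appel-type iodination of a primary homoallylic alcohol under buffered conditions that leave the trisubstituted alkenes alone.

Step 19
Reactants: 21 tert-butyl{[(1R,2R,3R)-2-(2-iodoethyl)-2-methyl-3-(prop-1-yn-1-yl)cyclopropyl]methoxy}diphenylsilane; 28 (1E,5E)-1-iodo-2,6,10-trimethylundeca-1,5,9-triene
Product: 33 tert-butyl{[(1R,2R,3R)-2-methyl-3-(prop-1-yn-1-yl)-2-[(3E,7E)-4,8,12-trimethyltrideca-3,7,11-trien-1-yl]cyclopropyl]methoxy}diphenylsilane, via alkylzinc iodide 32 (not isolated)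
Conditions: 21, Zn dust (activated with BrCH2CH2Br, Me3SiCl), LiCl, THF, 40 °C; then 28, PdCl2(dppf) (5 mol %), THF, 25 → 45 °C
Reagents that add atoms: none
Why: Negishi sp3–sp2 coupling; direct zinc insertion into the primary iodide tolerates the alkyne and silyl ether, oxidative addition of 28 to zerovalent palladium, transmetalation and reductive elimination keep the E geometry, and the wide-bite-angle diphosphine disfavours β-hydride elimination.

Step 20
Reactants: 33 tert-butyl{[(1R,2R,3R)-2-methyl-3-(prop-1-yn-1-yl)-2-[(3E,7E)-4,8,12-trimethyltrideca-3,7,11-trien-1-yl]cyclopropyl]methoxy}diphenylsilane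
Product: 35 tert-butyl{[(1R,2R,3S)-3-[(1E)-2-iodoprop-1-en-1-yl]-2-methyl-2-[(3E,7E)-4,8,12-trimethyltrideca-3,7,11-trien-1-yl]cyclopropyl]methoxy}diphenylsilane, via alkenylzirconocene chloride 34 (not isolated)
Conditions: Cp2Zr(H)Cl (2.5 equiv), THF, 25 → 50 °C; then I2, THF, 0 °C
Reagents that add atoms: iodine, II
Why: Schwartz hydrozirconation adds Zr–H syn to the alkyne, and with excess hydride the regioisomers equilibrate to the one with zirconium on the less hindered methyl-bearing carbon; iodinolysis with retention should place iodine trans to ring A, the geometry that becomes E after coupling, while trisubstituted alkenes react far more slowly.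

Step 21
Reactants: 31 (3E,7E)-1-iodo-4,8,12-trimethyltrideca-3,7,11-triene; 35 tert-butyl{[(1R,2R,3S)-3-[(1E)-2-iodoprop-1-en-1-yl]-2-methyl-2-[(3E,7E)-4,8,12-trimethyltrideca-3,7,11-trien-1-yl]cyclopropyl]methoxy}diphenylsilane
Product: 37 tert-butyl{[(1R,2R,3R)-2-methyl-3-[(1E,5E,9E)-2,6,10,14-tetramethylpentadeca-1,5,9,13-tetraen-1-yl]-2-[(3E,7E)-4,8,12-trimethyltrideca-3,7,11-trien-1-yl]cyclopropyl]methoxy}diphenylsilane, via homofarnesylzinc iodide 36 (not isolated)
Conditions: 31, Zn dust (activated), LiCl, THF, 40 °C; then 35, PdCl2(dppf) (5 mol %), THF, 25 → 45 °C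
Reagents that add atoms: none
Why: Second Negishi sp3–sp2 coupling, of a homoallylic zinc reagent with the α-methyl alkenyl iodide; the alkenyl carbon keeps its configuration, so the chain should end up trans to ring A (1E).

Step 22
Reactants: 37 tert-butyl{[(1R,2R,3R)-2-methyl-3-[(1E,5E,9E)-2,6,10,14-tetramethylpentadeca-1,5,9,13-tetraen-1-yl]-2-[(3E,7E)-4,8,12-trimethyltrideca-3,7,11-trien-1-yl]cyclopropyl]methoxy}diphenylsilane
Product: 38 {(1R,2R,3R)-2-methyl-3-[(1E,5E,9E)-2,6,10,14-tetramethylpentadeca-1,5,9,13-tetraen-1-yl]-2-[(3E,7E)-4,8,12-trimethyltrideca-3,7,11-trien-1-yl]cyclopropyl}methanol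
Conditions: Bu4NF, THF, 25 °C; chromatography on Et3N-deactivated silica
Reagents that add atoms: none
Why: Fluoride cleavage of the Si–O bond under basic, non-acidic conditions, which should leave the vinylcyclopropylcarbinol and the polyene untouched.

## Compound list

1 | (2S,5S)-hexane-2,5-diol | C[C@H](O)CC[C@H](C)O | starting material
2 | (2S,5S)-hexane-2,5-diyl dimethanesulfonate | C[C@H](OS(C)(=O)=O)CC[C@H](C)OS(C)(=O)=O | intermediate
3 | (2R,5R)-2,5-dimethylthiolane | C[C@@H]1CC[C@@H](C)S1 | intermediate
4 | ethyl bromoacetate | CCOC(=O)CBr | starting material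
5 | (2R,5R)-1-(2-ethoxy-2-oxoethyl)-2,5-dimethylthiolan-1-ium bromide | CCOC(=O)C[S+]1[C@H](C)CC[C@H]1C.[Br-] | intermediate
6 | ethyl 2-[(2R,5R)-2,5-dimethylthiolan-1-ium-1-yl]acetate ylide | CCOC(=O)[CH-][S+]1[C@H](C)CC[C@H]1C | intermediate
7 | 3-methylcyclopent-2-en-1-one | CC1=CC(=O)CC1 | starting material
8 | (3R)-3-{2-ethoxy-1-[(2R,5R)-2,5-dimethylthiolan-1-ium-1-yl]-2-oxoethyl}-3-methylcyclopent-1-en-1-olate (betaine, side-chain carbon epimerisable) | CCOC(=O)C([S+]1[C@H](C)CC[C@H]1C)[C@]2(C)CCC([O-])=C2 | intermediate
9 | ethyl (1R,5R,6R)-5-methyl-2-oxobicyclo[3.1.0]hexane-6-carboxylate | O=C2[C@@H]1[C@@H](C(=O)OCC)[C@]1(C)CC2 | intermediate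
10 | ethyl (1R,5R,6R)-2-[(tert-butyldimethylsilyl)oxy]-5-methylbicyclo[3.1.0]hex-2-ene-6-carboxylate | CC(C)(C)[Si](C)(C)OC2[C@@H]1[C@@H](C(=O)OCC)[C@]1(C)CC=2 | intermediate
11 | {(1R,5S,6R)-2-[(tert-butyldimethylsilyl)oxy]-5-methylbicyclo[3.1.0]hex-2-en-6-yl}methanol | CC(C)(C)[Si](C)(C)OC2[C@@H]1[C@@H](CO)[C@]1(C)CC=2 | intermediate
12 | tert-butyl({(1R,5S,6R)-2-[(tert-butyldimethylsilyl)oxy]-5-methylbicyclo[3.1.0]hex-2-en-6-yl}methoxy)diphenylsilane | CC(C)(C)[Si](C)(C)OC2[C@@H]1[C@@H](CO[Si](c3ccccc3)(c3ccccc3)C(C)(C)C)[C@]1(C)CC=2 | intermediate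
13 | tert-butyldimethylsilyl (1R,2S,3R)-3-{[(tert-butyldiphenylsilyl)oxy]methyl}-2-methyl-2-(2-oxoethyl)cyclopropane-1-carboxylate | CC(C)(C)[Si](C)(C)OC(=O)[C@@H]1[C@@H](CO[Si](c2ccccc2)(c2ccccc2)C(C)(C)C)[C@]1(C)CC=O | intermediate
14 | (1R,2S,3R)-3-{[(tert-butyldiphenylsilyl)oxy]methyl}-2-(2-hydroxyethyl)-2-methylcyclopropane-1-carboxylic acid | OC(=O)[C@@H]1[C@@H](CO[Si](c2ccccc2)(c2ccccc2)C(C)(C)C)[C@]1(C)CCO | intermediate
15 | (1R,6S,7R)-7-{[(tert-butyldiphenylsilyl)oxy]methyl}-6-methyl-3-oxabicyclo[4.1.0]heptan-2-one | O=C2[C@@H]1[C@@H](CO[Si](c3ccccc3)(c3ccccc3)C(C)(C)C)[C@]1(C)CCO2 | intermediate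
16 | (1R,6S,7R)-7-{[(tert-butyldiphenylsilyl)oxy]methyl}-6-methyl-3-oxabicyclo[4.1.0]heptan-2-ol (both C2 epimers) | OC2[C@@H]1[C@@H](CO[Si](c3ccccc3)(c3ccccc3)C(C)(C)C)[C@]1(C)CCO2 | intermediate
17 | (1R,2S,3R)-3-{[(tert-butyldiphenylsilyl)oxy]methyl}-2-(2-hydroxyethyl)-2-methylcyclopropane-1-carbaldehyde | O=C[C@@H]1[C@@H](CO[Si](c2ccccc2)(c2ccccc2)C(C)(C)C)[C@]1(C)CCO | intermediate
18 | 2-[(1R,2R,3S)-2-{[(tert-butyldiphenylsilyl)oxy]methyl}-3-ethynyl-1-methylcyclopropyl]ethan-1-ol | C#C[C@@H]1[C@@H](CO[Si](c2ccccc2)(c2ccccc2)C(C)(C)C)[C@]1(C)CCO | intermediate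
19 | dilithium salt of 18 (lithium alkoxide and lithium acetylide) | [Li]C#C[C@@H]1[C@@H](CO[Si](c2ccccc2)(c2ccccc2)C(C)(C)C)[C@]1(C)CCO[Li] | intermediate
20 | 2-[(1R,2R,3R)-2-{[(tert-butyldiphenylsilyl)oxy]methyl}-1-methyl-3-(prop-1-yn-1-yl)cyclopropyl]ethan-1-ol | CC#C[C@@H]1[C@@H](CO[Si](c2ccccc2)(c2ccccc2)C(C)(C)C)[C@]1(C)CCO | intermediate
21 | tert-butyl{[(1R,2R,3R)-2-(2-iodoethyl)-2-methyl-3-(prop-1-yn-1-yl)cyclopropyl]methoxy}diphenylsilane | CC#C[C@@H]1[C@@H](CO[Si](c2ccccc2)(c2ccccc2)C(C)(C)C)[C@]1(C)CCI | intermediate
22 | (2E)-1-bromo-3,7-dimethylocta-2,6-diene (geranyl bromide) | CC(C)=CCC/C(C)=C/CBr | starting material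
23 | trimethyl(prop-1-yn-1-yl)silane | CC#C[Si](C)(C)C | starting material
24 | [3-(trimethylsilyl)prop-2-yn-1-yl]lithium | [Li]CC#C[Si](C)(C)C | intermediate
25 | [(5E)-6,10-dimethylundeca-5,9-dien-1-yn-1-yl]trimethylsilane | CC(C)=CCC/C(C)=C/CCC#C[Si](C)(C)C | intermediate
26 | (5E)-6,10-dimethylundeca-5,9-dien-1-yne | CC(C)=CCC/C(C)=C/CCC#C | intermediate
27 | dimethyl[(1E,5E)-2,6,10-trimethylundeca-1,5,9-trien-1-yl]alumane | CC(C)=CCC/C(C)=C/CC/C(C)=C/[Al](C)C | intermediate
28 | (1E,5E)-1-iodo-2,6,10-trimethylundeca-1,5,9-triene | CC(C)=CCC/C(C)=C/CC/C(C)=C/I | intermediate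
29 | [(1E,5E)-2,6,10-trimethylundeca-1,5,9-trien-1-yl]lithium | [Li]/C=C(\C)CC/C=C(\C)CCC=C(C)C | intermediate
30 | (3E,7E)-4,8,12-trimethyltrideca-3,7,11-trien-1-ol | CC(C)=CCC/C(C)=C/CC/C(C)=C/CCO | intermediate
31 | (3E,7E)-1-iodo-4,8,12-trimethyltrideca-3,7,11-triene | CC(C)=CCC/C(C)=C/CC/C(C)=C/CCI | intermediate
32 | iodo{2-[(1R,2R,3R)-2-{[(tert-butyldiphenylsilyl)oxy]methyl}-1-methyl-3-(prop-1-yn-1-yl)cyclopropyl]ethyl}zinc | CC#C[C@@H]1[C@@H](CO[Si](c2ccccc2)(c2ccccc2)C(C)(C)C)[C@]1(C)CC[Zn]I | intermediate
33 | tert-butyl{[(1R,2R,3R)-2-methyl-3-(prop-1-yn-1-yl)-2-[(3E,7E)-4,8,12-trimethyltrideca-3,7,11-trien-1-yl]cyclopropyl]methoxy}diphenylsilane | CC#C[C@@H]1[C@@H](CO[Si](c2ccccc2)(c2ccccc2)C(C)(C)C)[C@]1(C)CC/C=C(\C)CC/C=C(\C)CCC=C(C)C | intermediate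
34 | chlorobis(cyclopentadienyl)zirconium alkenyl derived from 33 (zirconium on the methyl-bearing alkene carbon, trans to ring A) | Cl[Zr](C1C=CC=C1)(C1C=CC=C1)/C(C)=C/[C@@H]1[C@@H](CO[Si](c2ccccc2)(c2ccccc2)C(C)(C)C)[C@]1(C)CC/C=C(\C)CC/C=C(\C)CCC=C(C)C | intermediate
35 | tert-butyl{[(1R,2R,3S)-3-[(1E)-2-iodoprop-1-en-1-yl]-2-methyl-2-[(3E,7E)-4,8,12-trimethyltrideca-3,7,11-trien-1-yl]cyclopropyl]methoxy}diphenylsilane | I/C(C)=C/[C@@H]1[C@@H](CO[Si](c2ccccc2)(c2ccccc2)C(C)(C)C)[C@]1(C)CC/C=C(\C)CC/C=C(\C)CCC=C(C)C | intermediate
36 | iodo[(3E,7E)-4,8,12-trimethyltrideca-3,7,11-trien-1-yl]zinc | CC(C)=CCC/C(C)=C/CC/C(C)=C/CC[Zn]I | intermediate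
37 | tert-butyl{[(1R,2R,3R)-2-methyl-3-[(1E,5E,9E)-2,6,10,14-tetramethylpentadeca-1,5,9,13-tetraen-1-yl]-2-[(3E,7E)-4,8,12-trimethyltrideca-3,7,11-trien-1-yl]cyclopropyl]methoxy}diphenylsilane | CC(C)=CCC/C(C)=C/CC/C(C)=C/CC/C(C)=C/[C@@H]1[C@@H](CO[Si](c2ccccc2)(c2ccccc2)C(C)(C)C)[C@]1(C)CC/C=C(\C)CC/C=C(\C)CCC=C(C)C | intermediate
38 | {(1R,2R,3R)-2-methyl-3-[(1E,5E,9E)-2,6,10,14-tetramethylpentadeca-1,5,9,13-tetraen-1-yl]-2-[(3E,7E)-4,8,12-trimethyltrideca-3,7,11-trien-1-yl]cyclopropyl}methanol | CC(C)=CCC/C(C)=C/CC/C(C)=C/CC/C(C)=C/[C@@H]1[C@@H](CO)[C@]1(C)CC/C=C(\C)CC/C=C(\C)CCC=C(C)C | target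

## Step count and least certain steps

Total: 22 steps. Longest linear sequence: 17 steps (steps 1–13 and 19–22, from 1). The side-chain branch from 22 runs through steps 14–18 and joins the main line at step 19 (as 28) and step 21 (as 31).

**Step 5 (key step).** The conjugate addition to a β,β-disubstituted enone may be slow enough for the ylide to decompose. Face discrimination by the simple thiolane may be weak, and reversible betaine formation may erode it further. The result would be low conversion or low enantiomeric purity of 9. The fallback sets out from 7 and returns at 9. Commercial (2-ethoxy-2-oxoethyl)dimethylsulfonium bromide and DBU in toluene generate ethyl 2-(dimethyl-λ4-sulfanylidene)acetate F1, which cyclopropanates 7 to the racemic exo keto ester F2. Saponification with LiOH gives the racemic keto acid F3. Crystallisation with enantiopure 1-phenylethylamine gives the salt F4 of the wanted enantiomer (the hand of the amine is chosen by trial so that this salt is the less soluble one). Acidification gives the acid F5, and EtI with K2CO3 in DMF returns 9.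

**Step 11.** The six-membered lactol may open to its aldehyde form too slowly, so the diazophosphonate is consumed by methanol before it reacts. Base-induced epimerisation at Ca in the open form is a lesser concern. The fallback sets out from 15 and returns at 20, and also bypasses the dianion methylation of step 12. Aminolysis of 15 with MeNHOMe·HCl and Me3Al gives the hydroxy Weinreb amide F9, which is silylated with Et3SiCl to F10. Reduction with i-Bu2AlH gives the aldehyde F11, which cannot close to a lactol. The same homologation gives the triethylsilyl ether of 18, F12. Lithiation and MeI give the triethylsilyl ether of 20, F13. PPTS in MeOH removes the triethylsilyl group selectively and gives 20.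

**Step 9.** Ozone may transfer one oxygen atom to the enol ether (α-oxygenation) instead of cleaving it, and lactonisation may be incomplete. The fallback sets out from 12 and returns at 15. Dihydroxylation of 12 with OsO4 (cat.) and N-methylmorpholine N-oxide gives the α-hydroxy ketone F6. Pb(OAc)4 in MeOH/benzene cleaves it to the aldehyde methyl ester F7. NaBH4 gives the hydroxy ester F8, which lactonises to 15 with catalytic TsOH.

**Step 19.** Zinc insertion or transmetalation may be slow, leading to protodemetalation of the arm or β-hydride elimination at palladium, and the alkylpalladium intermediate may add across the neighbouring cis propynyl group instead of undergoing reductive elimination. The fallback reverses the polarity and avoids palladium; it sets out from 28 and 21 and returns at 33. Iodine–lithium exchange on 28 (t-BuLi, Et2O, −78 °C) gives the alkenyllithium 29, the intermediate of step 17, which is alkylated by iodide 21 in THF/HMPA with retention of alkene geometry to give 33. No compound outside the compound list arises on this path (F0).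

**Step 20.** Regiochemical equilibration of the alkenylzirconium may be incomplete, and prolonged heating may start to hydrometalate chain alkenes. A regioisomeric iodide would be carried forward unseen. The fallback sets out from 33 and returns at 35. Palladium-catalysed syn hydrostannation (Bu3SnH, PdCl2(PPh3)2, THF) gives the tributylstannyl analogue of 35, F14, which is isolable and can be freed of its regioisomer by chromatography. Iododestannylation with I2 at 0 °C, with retention, gives 35.

## Further compounds

F1 | step 5 | ethyl 2-(dimethyl-λ4-sulfanylidene)acetate | CCOC(=O)[CH-][S+](C)C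
F2 | step 5 | racemic ethyl (1R*,5R*,6R*)-5-methyl-2-oxobicyclo[3.1.0]hexane-6-carboxylate | O=C2[C@@H]1[C@@H](C(=O)OCC)[C@]1(C)CC2.O=C2[C@H]1[C@H](C(=O)OCC)[C@@]1(C)CC2
F3 | step 5 | racemic (1R*,5R*,6R*)-5-methyl-2-oxobicyclo[3.1.0]hexane-6-carboxylic acid | O=C2[C@@H]1[C@@H](C(=O)O)[C@]1(C)CC2.O=C2[C@H]1[C@H](C(=O)O)[C@@]1(C)CC2
F4 | step 5 | 1-phenylethan-1-aminium (1R,5R,6R)-5-methyl-2-oxobicyclo[3.1.0]hexane-6-carboxylate (the structure does not show the hand of the amine) | O=C2[C@@H]1[C@@H](C(=O)[O-])[C@]1(C)CC2.CC([NH3+])c1ccccc1
F5 | step 5 | (1R,5R,6R)-5-methyl-2-oxobicyclo[3.1.0]hexane-6-carboxylic acid | O=C2[C@@H]1[C@@H](C(=O)O)[C@]1(C)CC2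
F6 | step 9 | (1R,5S,6R)-6-{[(tert-butyldiphenylsilyl)oxy]methyl}-3-hydroxy-5-methylbicyclo[3.1.0]hexan-2-one (C3 epimers) | O=C2[C@@H]1[C@@H](CO[Si](c3ccccc3)(c3ccccc3)C(C)(C)C)[C@]1(C)CC2O
F7 | step 9 | methyl (1R,2S,3R)-3-{[(tert-butyldiphenylsilyl)oxy]methyl}-2-methyl-2-(2-oxoethyl)cyclopropane-1-carboxylate | COC(=O)[C@@H]1[C@@H](CO[Si](c2ccccc2)(c2ccccc2)C(C)(C)C)[C@]1(C)CC=O
F8 | step 9 | methyl (1R,2S,3R)-3-{[(tert-butyldiphenylsilyl)oxy]methyl}-2-(2-hydroxyethyl)-2-methylcyclopropane-1-carboxylate | COC(=O)[C@@H]1[C@@H](CO[Si](c2ccccc2)(c2ccccc2)C(C)(C)C)[C@]1(C)CCO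
F9 | step 11 | (1R,2S,3R)-3-{[(tert-butyldiphenylsilyl)oxy]methyl}-2-(2-hydroxyethyl)-N-methoxy-N,2-dimethylcyclopropane-1-carboxamide | CON(C)C(=O)[C@@H]1[C@@H](CO[Si](c2ccccc2)(c2ccccc2)C(C)(C)C)[C@]1(C)CCO
F10 | step 11 | (1R,2S,3R)-3-{[(tert-butyldiphenylsilyl)oxy]methyl}-N-methoxy-N,2-dimethyl-2-{2-[(triethylsilyl)oxy]ethyl}cyclopropane-1-carboxamide | CON(C)C(=O)[C@@H]1[C@@H](CO[Si](c2ccccc2)(c2ccccc2)C(C)(C)C)[C@]1(C)CCO[Si](CC)(CC)CC
F11 | step 11 | (1R,2S,3R)-3-{[(tert-butyldiphenylsilyl)oxy]methyl}-2-methyl-2-{2-[(triethylsilyl)oxy]ethyl}cyclopropane-1-carbaldehyde | O=C[C@@H]1[C@@H](CO[Si](c2ccccc2)(c2ccccc2)C(C)(C)C)[C@]1(C)CCO[Si](CC)(CC)CC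
F12 | step 11 | triethylsilyl ether of 18 | C#C[C@@H]1[C@@H](CO[Si](c2ccccc2)(c2ccccc2)C(C)(C)C)[C@]1(C)CCO[Si](CC)(CC)CC
F13 | step 11 | triethylsilyl ether of 20 | CC#C[C@@H]1[C@@H](CO[Si](c2ccccc2)(c2ccccc2)C(C)(C)C)[C@]1(C)CCO[Si](CC)(CC)CC
F0 | step 19 | none | none
F14 | step 20 | tributylstannyl analogue of 35 (tin in place of iodine, same alkene geometry) | CCCC[Sn](CCCC)(CCCC)/C(C)=C/[C@@H]1[C@@H](CO[Si](c2ccccc2)(c2ccccc2)C(C)(C)C)[C@]1(C)CC/C=C(\C)CC/C=C(\C)CCC=C(C)C
A1 | alternative 1 | tert-butyldimethylsilyl ether of 38 | CC(C)=CCC/C(C)=C/CC/C(C)=C/CC/C(C)=C/[C@@H]1[C@@H](CO[Si](C)(C)C(C)(C)C)[C@]1(C)CC/C=C(\C)CC/C=C(\C)CCC=C(C)C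
A2 | alternative 1 | bis(1,3-dioxoisoindolin-2-yl) ester of the ring A diacid (4-carboxy-2-methylbut-1-enyl on Ca, 2-carboxyethyl on Cc, silyloxymethyl on Cb) | O=C(ON1C(=O)c2ccccc2C1=O)CC/C(C)=C/[C@@H]1[C@@H](CO[Si](C)(C)C(C)(C)C)[C@]1(C)CCC(=O)ON1C(=O)c2ccccc2C1=O
A3 | alternative 2 | cis-fused 3-oxabicyclo[3.1.0]hexan-2-one with the (3E,7E)-trimethyltridecatrienyl chain on C1 and the (1E,5E,9E)-tetraenyl group exo on C6 | CC(C)=CCC/C(C)=C/CC/C(C)=C/CC/C(C)=C/[C@@H]1[C@@H](COC2=O)[C@]12CC/C=C(\C)CC/C=C(\C)CCC=C(C)C
A4 | alternative 2 | (2E,4E,8E,12E)-5,9,13,17-tetramethyloctadeca-2,4,8,12,16-pentaen-1-yl (5E,9E)-2-diazo-6,10,14-trimethylpentadeca-5,9,13-trienoate | [N-]=[N+]=C(CC/C=C(\C)CC/C=C(\C)CCC=C(C)C)C(=O)OC/C=C/C=C(\C)CC/C=C(\C)CC/C=C(\C)CCC=C(C)C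
A5 | alternative 3 | methyl (1R,5R,6R)-5-methyl-2-oxobicyclo[3.1.0]hexane-6-carboxylate | O=C2[C@@H]1[C@@H](C(=O)OC)[C@]1(C)CC2
A6 | alternative 3 | methyl (1R,3R)-3-(2-diazoacetyl)-2,2-dimethylcyclopropane-1-carboxylate | [N-]=[N+]=CC(=O)[C@@H]1[C@@H](C(=O)OC)C1(C)C
A7 | alternative 3 | (1R,3R)-2,2-dimethyl-3-(2-methylprop-1-en-1-yl)cyclopropane-1-carboxylic acid (trans-chrysanthemic acid) | CC(C)=C[C@@H]1[C@@H](C(=O)O)C1(C)C
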